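The noon run held twice the percent of G of the dawn run at 2.50 min, on 4.00 times the charge.

| setting | dawn | noon | flask |
|---|---|---|---|
| D | 21 mM | 84 mM | 42 mM |
| Z | 21 mM | 84 mM | 42 mM |
| J | 3 equiv | 3 equiv | 3.00 equiv |
| E | 5.3 mol% | 5.3 mol% | 5.3 mol% |
| X | 1 mol% | 1 mol% | 1 mol% |
| remark | run made earlier | run made earlier |  |
| time |  |  | 2.5 min |

- dawn (time / min: G / %, D / %): 0.200: 1.6, 48.0; 0.667: 1.5, 50.9; 1.00: 2.0, 48.8; 1.50: 2.8, 46.8; 2.50: 5.9, 45.0; 3.00: 7.2, 42.5
- noon (time / min: G / %, D / %): 0.500: 1.7, 48.9; 1.00: 5.1, 47.3; 1.50: 6.7, 45.0; 2.00: 10.8, 41.9; 2.50: 11.8, 40.8; 3.00: 14.3, 40.5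

(scatter of a reading: 1 percentage point)

- E is single-handed; D and Z are mirror images of each other, charged as a racemate, each of them at the stated concentration
- solid, in amounts per volume of the solution: J
- at the start none of J is in solution

- cedar: doubling the solubility of J, all else as stated
- larch: doubling the dissolution coefficient of J, all else as stated
- maple: doubling the amount of E, all else as stated

1. G at 2.5 min, in percent of the D and Z together charged
2. the change that raises the amount of G at 2.5 min, in percent of the D and Z together charged most ("none" if none brings more than 2 percentage points) (cedar / larch / maple / none)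
3. amount of G at 2.5 min, in percent of the D and Z together charged, after maple

The flask's charge is the geometric mean of those two charges, so I took the geometric mean of their G at that time and reckoned 8.34 %. But the D column says more. I divided the G gained by the D lost and pooled the readings of both runs at 3.00 min; this gave the G made per D lost up to that time, g 1.26, a reading that carries the scatter and belongs to that point of the runs. Each G takes one D, so a g above 1 means that D was being refilled, and I suspected Z with X, which is a dynamic kinetic resolution.

The forecast gave 8.7 % of G, cedar as the best change and 12 % after maple, holding that “dissolved J builds up slowly and sits below saturation”.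

The flask gave 10.4 % of G and 15.9 % after maple, and cedar was the best change, worth 8.9 percentage points.

    L + E + D → E + G (k = 4800 M⁻² min⁻¹)
    L + E + Z → E + Q (k = 1800 M⁻² min⁻¹)
    D + X ⇌ Z + X, rate k3*[X]*[D] forward; the back reaction follows from the equilibrium constant (k = 1700 M⁻¹ min⁻¹)
    J ⇌ L, rate k4*(cs4 - [L]) while solid is left; crystals form when [L] > cs4 (solubility = 18.0 mM, k = 0.990 min⁻¹)

Here L is dissolved J and Q the product of Z. At 2.50 min the flask's step to G used D at 0.17 of the forward rate from D to Z, and D and Z stood at 41.8 % and 43.8 %. At 0.938 min L went to G 2.6 times as fast as to Q. The flask's g at 2.50 min was 1.27, beside the 1.26 read from the runs. The same flask read at 10 min, with G 41.1 % and D 20.7 %, had a g of 1.40, which is 1.11 times that 1.26.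

Readings and results stem from a simulated flask for an exercise, noise included.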